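**Strategy.** Ring A, the seven-membered lactone O–C3(=O)–C2=C1–C10–C5–C4(CH3)2, is cut at C4–C5 and at C1=C2. Its four atoms C2–C3(=O)–O–C4 are an acetone enol ester of an acetic acid unit, and they span the 1,3-related carbons C1 and C5 that flank quaternary C10. One (4+3) operation builds ring A on ring B: a hydrogen-atom-transfer Giese addition of an isopropenyl phosphonoacetate to a 4-formyl-4-methylcyclohexenone, followed in the same flask by intramolecular Horner–Wadsworth–Emmons closure. The C7 ketone left behind then drives ring-B elaboration and a double Michael union with a butenolide silyl enol ether that assembles the bicyclo[2.2.2]octane; alkylation closes the cyclopentane.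

Key step: step 3

Remark: locants are terpenoid-style: ring A C1=C2–C3(=O)–O–C4(CH3)2–C5–C10; ring B C5–C10; C11 on C9; C12 on C8; cage ring C1′(H)–C2′H2–C3′(CH3)–C4′(=O)–C5′(CH3)–C6′, with lactone C7′(=O) on C1′ and C8′H2–O on C6′; α is the face opposite the C10 methyl. The (R,R)-catalyst of step 2 is assumed to deliver (R)-7 (otherwise its mirror image is used). Compounds 24–28 are drawn with C5′ unspecified (epimers) and C1′ as in the target; both centres are expected to converge in step 14.

Step 1
Reactants: 1 2-(diethoxyphosphoryl)acetic acid; 2 propyne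
Product: 3 prop-1-en-2-yl 2-(diethoxyphosphoryl)acetate
Conditions: [RuCl2(p-cymene)]2 (1 mol %), P(2-furyl)3, Na2CO3 (cat.), toluene, 50 °C, sealed vessel
Reagents that add atoms: none
Why: Ruthenium-catalysed Markovnikov addition of the carboxylic acid across the terminal alkyne should give the isopropenyl (enol) ester directly; no stereocentre is formed.

Step 2
Reactants: 4 methacrolein; 5 (E)-3-(tert-butyldimethylsilyloxy)-N,N-dimethylbuta-1,3-dien-1-amine
Product: 7 (R)-1-methyl-4-oxocyclohex-2-ene-1-carbaldehyde, via cycloadduct 6 (not isolated)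
Conditions: (R,R)-[Cr(salen)]SbF6 (5 mol %), 4 Å MS, CH2Cl2, −40 °C; then 1 M HCl, THF, 0 °C
Reagents that add atoms: none
Why: Catalytic enantioselective Diels–Alder reaction of the α-substituted acrolein with the 1-amino-3-siloxy diene, the chiral chromium salen Lewis acid blocking one face of the bound aldehyde, should set quaternary C10, and acid then hydrolyses the silyl enol ether and eliminates dimethylamine to unveil the enone.

Step 3
Reactants: 7 (R)-1-methyl-4-oxocyclohex-2-ene-1-carbaldehyde; 3 prop-1-en-2-yl 2-(diethoxyphosphoryl)acetate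
Product: 9 trans-fused ring A/ring B keto lactone (C1=C2 enoate lactone; C7 ketone), via Giese adduct 8 (not isolated)
Conditions: Fe(acac)3 (30 mol %), PhSiH3, EtOH/(CH2OH)2, 60 °C; then LiCl, DBU, MeCN, 25 °C, high dilution (one pot)
Reagents that add atoms: none
Why: Hydrogen-atom transfer from an iron hydride to the isopropenyl ester gives the tertiary α-acyloxy radical (C4), which adds in a Giese fashion to C5, the β-carbon of the enone; reduction and protonation give phosphonate 8, and after addition of LiCl/DBU the phosphonate carbanion (C2) condenses with the neopentyl aldehyde (C1) in an intramolecular Horner–Wadsworth–Emmons reaction. The closest known reaction types are the iron-mediated reductive cross-coupling of heteroatom-substituted olefins with enones and the Masamune–Roush olefinative closure of unsaturated lactones. Ring A closes at C1=C2 by 7-exo-trig attack of the C2 carbanion on the aldehyde and syn-elimination of phosphate, the ring enforcing the Z geometry. The C5 stereocentre is controlled by C10: the radical should attack axially, anti to the pseudoaxial formyl group (smaller than methyl), which places C4 trans to C1 and cis to the C10 methyl, the diequatorial arrangement needed for the trans-fused lactone. The step needs hydrogen-atom transfer to the electron-rich enol ester and not to the enone, attack at C5, and olefination of the aldehyde in preference to the C7 ketone; these are secured by the polarity match of the nucleophilic radical with the enone β-carbon, by keeping the radical stage base-free so that the phosphonate stays silent, and by the higher electrophilicity of the aldehyde.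

Step 4
Reactants: 9 trans-fused ring A/ring B keto lactone
Product: 10 C7 trimethylsilyl enol ether of 9 (C7=C8)
Conditions: LDA, THF, −78 °C; TMSCl
Reagents that add atoms: chlorotrimethylsilane C[Si](C)(C)Cl
Why: Kinetic deprotonation should occur at C8, the α-methylene remote from the congested C5 position next to the gem-dimethyl carbon, and O-silylation fixes this enolate regiochemistry.

Step 5
Reactants: 10 C7 trimethylsilyl enol ether of 9
Product: 11 enone lactone (9 with a C8=C9 double bond)
Conditions: Pd(OAc)2 (10 mol %), O2 (1 atm), DMSO, 25 °C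
Reagents that add atoms: none
Why: Saegusa–Ito oxidation through a palladium enolate and β-hydride elimination should place the new double bond at C8=C9 regiospecifically, the non-enolisable enoate lactone being inert.

Step 6
Reactants: 11 enone lactone; 12 (chloromethyl)(isopropoxy)dimethylsilane
Product: 15 keto lactone bearing C9α-CH2SiMe2(OiPr) and C8-CH2OH (C8 epimers), via Grignard reagent 13 (not isolated), via silyl enol ether 14 (not isolated)
Conditions: 12, Mg, THF; then 11, CuI (10 mol %), TMSCl, THF, −78 °C; then aq. HCHO, Yb(OTf)3 (10 mol %), THF, 25 °C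
Reagents that add atoms: formaldehyde C=O
Why: Copper-catalysed conjugate addition should deliver C11 axially to C9 from the α-face, anti to the axial C10 methyl of the trans-fused bicycle, and the regiodefined silyl enol ether is then hydroxymethylated at C8 by an aqueous Mukaiyama aldol reaction (the C8 configuration is lost in step 8).

Step 7
Reactants: 15 keto lactone bearing C9α-CH2SiMe2(OiPr) and C8-CH2OH
Product: 16 diol (C11–OH on C9α-CH2; C12–OH on C8-CH2)
Conditions: KF, KHCO3, 30% H2O2, THF/MeOH, 25 °C
Reagents that add atoms: hydrogen peroxide OO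
Why: Tamao–Fleming oxidation converts the alkoxysilyl C–Si bond into C–OH, the weakly basic fluoride/bicarbonate medium being expected to leave the β-hydroxy ketone and both ester functions intact.

Step 8
Reactants: 16 diol
Product: 18 α-methylene ketone (C8=C12H2) carrying the C11 methanesulfonate, via bis-mesylate 17 (not isolated)
Conditions: MsCl, Et3N, CH2Cl2, −20 °C; then DBU, 0 °C
Reagents that add atoms: methanesulfonyl chloride CS(=O)(=O)Cl
Why: Both primary alcohols are mesylated and only the β-mesyloxy ketone undergoes E1cB elimination, which gives the exocyclic enone and leaves the unactivated C11 mesylate as the later leaving group.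

Step 9
Reactants: 19 2-methylpent-1-en-3-one
Product: 20 tert-butyldimethyl{[(3Z)-2-methylpenta-1,3-dien-3-yl]oxy}silane
Conditions: TBSOTf, Et3N, CH2Cl2, 0 °C
Reagents that add atoms: tert-butyldimethylsilyl trifluoromethanesulfonate CC(C)(C)[Si](C)(C)OS(=O)(=O)C(F)(F)F
Why: Soft enolisation of the ketone, whose only α-hydrogens are on the ethyl group, should give the (Z)-configured 2-silyloxy diene with the terminal methyl turned outward.

Step 10
Reactants: 20 tert-butyldimethyl{[(3Z)-2-methylpenta-1,3-dien-3-yl]oxy}silane; 21 methyl 4-hydroxybut-2-ynoate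
Product: 23 5-(tert-butyldimethylsilyloxy)-4,6-dimethyl-4,7-dihydro-2-benzofuran-1(3H)-one (racemic), via hydroxy ester cycloadduct 22 (not isolated)
Conditions: toluene, 120 °C, sealed tube, argon
Reagents that add atoms: none
Why: Diels–Alder reaction of the 2-silyloxy diene with the ynoate should follow the para rule (ester carbon bonded to the CH2 terminus), and the (Z)-γ-hydroxy enoate so formed lactonises on heating to the butenolide; the single stereocentre (C5′) is racemic and is erased later by enolisation.

Step 11
Reactants: 18 α-methylene ketone carrying the C11 methanesulfonate; 23 butenolide silyl enol ether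
Product: 26 bicyclo[2.2.2]octane diketone lactone (bonds C12–C3′ and C8–C6′ formed; C11–OMs retained), via mono-adduct 24 (not isolated), via silyl ketene acetal 25 (not isolated)
Conditions: TBSOTf (20 mol %), CH2Cl2, −78 → −20 °C; then 1 M HCl, THF, 0 °C
Reagents that add atoms: none
Why: In a silyl-triflate-catalysed tandem Mukaiyama–Michael sequence, C3′ of the silyl enol ether adds to C12, silyl transfer gives the C7 silyl enol ether, and C8 then adds to the butenolide β-carbon C6′ from the α-face of ring B (anti to the axial C10 methyl), with the bulky C7 silyloxy group over the flat C1′/C2′ bridge so that C9 and its CH2OMs arm lie beneath C5′.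

Step 12
Reactants: 26 bicyclo[2.2.2]octane diketone lactone
Product: 27 C7 p-toluenesulfonylhydrazone of 26
Conditions: TsNHNH2, PPTS (cat.), EtOH, 60 °C
Reagents that add atoms: p-toluenesulfonohydrazide Cc1ccc(cc1)S(=O)(=O)NN
Why: Condensation should occur only at the C7 ketone, because the C4′ ketone is buried in the cage between quaternary C3′ and the branched C5′.

Step 13
Reactants: 27 C7 p-toluenesulfonylhydrazone
Product: 28 7-deoxo mesylate (C7H2)
Conditions: catecholborane, CHCl3, 0 °C; then NaOAc·3H2O, 60 °C
Reagents that add atoms: none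
Why: Hydride addition to the C=N bond followed by acetate-induced loss of sulfinate and dinitrogen (Caglioti-type tosylhydrazone reduction) should turn C7 into CH2 under conditions that spare the lactones, the enoate and the mesylate.

Step 14
Reactants: 28 7-deoxo mesylate
Product: 29 andilesin C
Conditions: t-BuOK, t-BuOH/THF, 0 → 25 °C
Reagents that add atoms: none
Why: Enolisation at C5′, now the only ketone α-position bearing hydrogen, is followed by 5-exo-tet alkylation by the C11 mesylate, which can reach only the face of C5′ turned toward C9, so the cage dictates the new quaternary centre, while the base lets C1′ settle with the lactone carbonyl away from ring B.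

Compound list
1 | 2-(diethoxyphosphoryl)acetic acid | OC(=O)CP(=O)(OCC)OCC | starting material
2 | propyne | CC#C | starting material
3 | prop-1-en-2-yl 2-(diethoxyphosphoryl)acetate | CC(=C)OC(=O)CP(=O)(OCC)OCC | intermediate
4 | methacrolein (2-methylprop-2-enal) | CC(=C)C=O | starting material
5 | (E)-3-(tert-butyldimethylsilyloxy)-N,N-dimethylbuta-1,3-dien-1-amine | CN(C)/C=C/C(=C)O[Si](C)(C)C(C)(C)C | starting material
6 | (1R)-2-(dimethylamino)-1-methyl-4-(tert-butyldimethylsilyloxy)cyclohex-3-ene-1-carbaldehyde (amino group cis to CHO) | O=C[C@@]1(C)[C@@H](N(C)C)C=C(O[Si](C)(C)C(C)(C)C)CC1 | intermediate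
7 | (R)-1-methyl-4-oxocyclohex-2-ene-1-carbaldehyde | O=C[C@@]1(C)C=CC(=O)CC1 | intermediate
8 | 2-(2-formyl-2-methyl-5-oxocyclohexyl)propan-2-yl 2-(diethoxyphosphoryl)acetate (side chain trans to CHO and cis to CH3) | CC(C)(OC(=O)CP(=O)(OCC)OCC)[C@@H]1CC(=O)CC[C@@]1(C)C=O | intermediate
9 | trans-fused keto lactone: ring A lactone (C3=O; C1=C2; C4 gem-dimethyl) on ring B cyclohexanone (C7=O); C10 methyl β; C5–H α | CC1(C)OC(=O)C=C[C@@]2(C)[C@H]1CC(=O)CC2 | intermediate
10 | C7 trimethylsilyl enol ether of 9 (C7=C8) | CC1(C)OC(=O)C=C[C@@]2(C)[C@H]1CC(O[Si](C)(C)C)=CC2 | intermediate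
11 | enone lactone: 9 with C8=C9 double bond | CC1(C)OC(=O)C=C[C@@]2(C)[C@H]1CC(=O)C=C2 | intermediate
12 | (chloromethyl)(isopropoxy)dimethylsilane | CC(C)O[Si](C)(C)CCl | starting material
13 | [(isopropoxydimethylsilyl)methyl]magnesium chloride | CC(C)O[Si](C)(C)C[Mg]Cl | intermediate
14 | C7 trimethylsilyl enol ether (C7=C8) bearing C9α-CH2SiMe2(OiPr) | CC1(C)OC(=O)C=C[C@@]2(C)[C@H]1CC(O[Si](C)(C)C)=C[C@H]2C[Si](C)(C)OC(C)C | intermediate
15 | keto lactone bearing C9α-CH2SiMe2(OiPr) and C8-CH2OH (C8 epimers) | CC1(C)OC(=O)C=C[C@@]2(C)[C@H]1CC(=O)C(CO)[C@H]2C[Si](C)(C)OC(C)C | intermediate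
16 | diol: keto lactone bearing C9α-CH2OH (C11) and C8-CH2OH (C12) | CC1(C)OC(=O)C=C[C@@]2(C)[C@H]1CC(=O)C(CO)[C@H]2CO | intermediate
17 | bis(methanesulfonate) of 16 | CC1(C)OC(=O)C=C[C@@]2(C)[C@H]1CC(=O)C(COS(C)(=O)=O)[C@H]2COS(C)(=O)=O | intermediate
18 | α-methylene ketone: C8=C12H2; C9α-CH2OMs | CC1(C)OC(=O)C=C[C@@]2(C)[C@H]1CC(=O)C(=C)[C@H]2COS(C)(=O)=O | intermediate
19 | 2-methylpent-1-en-3-one | CCC(=O)C(C)=C | starting material
20 | tert-butyldimethyl{[(3Z)-2-methylpenta-1,3-dien-3-yl]oxy}silane | C/C=C(\O[Si](C)(C)C(C)(C)C)C(C)=C | intermediate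
21 | methyl 4-hydroxybut-2-ynoate | COC(=O)C#CCO | starting material
22 | methyl 4-(tert-butyldimethylsilyloxy)-2-(hydroxymethyl)-3,5-dimethylcyclohexa-1,4-diene-1-carboxylate (racemic) | COC(=O)C1=C(CO)C(C)C(O[Si](C)(C)C(C)(C)C)=C(C)C1 | intermediate
23 | 5-(tert-butyldimethylsilyloxy)-4,6-dimethyl-4,7-dihydro-2-benzofuran-1(3H)-one (racemic) | CC1C(O[Si](C)(C)C(C)(C)C)=C(C)CC2=C1COC2=O | intermediate
24 | mono-Michael adduct: C12–C3′ bond; C7 tert-butyldimethylsilyl enol ether (C7=C8); butenolide intact | CC1(C)OC(=O)C=C[C@@]2(C)[C@H]1CC(O[Si](C)(C)C(C)(C)C)=C(C[C@@]3(C)CC4=C(COC4=O)C(C)C3=O)[C@H]2COS(C)(=O)=O | intermediate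
25 | silyl ketene acetal of 26 (C1′=C7′; O-silylated lactone) | CC1(C)OC(=O)C=C[C@@]2(C)[C@H]1CC(=O)[C@]3(C[C@@]4(C)CC5=C(O[Si](C)(C)C(C)(C)C)OC[C@]53C(C)C4=O)[C@H]2COS(C)(=O)=O | intermediate
26 | bicyclo[2.2.2]octane diketone lactone: C12–C3′ and C8–C6′ bonds; C7=O; C5′–H; C11–OMs | CC1(C)OC(=O)C=C[C@@]2(C)[C@H]1CC(=O)[C@]3(C[C@@]4(C)C[C@@H]5C(=O)OC[C@]53C(C)C4=O)[C@H]2COS(C)(=O)=O | intermediate
27 | C7 p-toluenesulfonylhydrazone of 26 | CC1(C)OC(=O)C=C[C@@]2(C)[C@H]1CC(=NNS(=O)(=O)c6ccc(C)cc6)[C@]3(C[C@@]4(C)C[C@@H]5C(=O)OC[C@]53C(C)C4=O)[C@H]2COS(C)(=O)=O | intermediate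
28 | 7-deoxo derivative of 26 (C7H2; C11–OMs) | CC1(C)OC(=O)C=C[C@@]2(C)[C@H]1CC[C@]3(C[C@@]4(C)C[C@@H]5C(=O)OC[C@]53C(C)C4=O)[C@H]2COS(C)(=O)=O | intermediate
29 | andilesin C | CC1(C)OC(=O)C=C[C@@]2(C)[C@H]1CC[C@@]13C[C@@]4(C)C[C@@H]5C(=O)OC[C@]51[C@@](C)(C[C@@H]23)C4=O | target

Total step count: 14. Longest linear sequence: 11 steps (steps 2–8 and 11–14).

Steps most likely to fail

Step 11. The first Michael addition may pair the two prochiral faces the wrong way round, which gives a cage of the opposite sense with respect to ring B that cannot close in step 14. The second addition, which joins two fully substituted carbons, may also stall so that protodesilylation takes over. The fallback makes the C5′–C11 bond first and lets a base-mediated double Michael addition, now steered by that tether, build the cage; it sets out from 15 and 23 and comes back at 29. Silylation of 15 (TBSCl, imidazole) should give silyl ether F1. Tamao–Fleming oxidation should give alcohol F2, and Appel iodination iodide F3. Desilylation of 23 (TBAF, AcOH) should give keto butenolide F4, whose doubly activated C5′–H is alkylated by F3 (Cs2CO3, DMF) to the C5′-quaternary ketone F5 (the C5′ epimers are separated). HF·pyridine should give β-hydroxy ketone F6, and acid-catalysed dehydration (TsOH, benzene, reflux) enone F7. LiHMDS should then trigger the intramolecular double Michael addition (C3′ enolate to C12, then C8 to C6′) to cage ketone F8. F8 is deoxygenated through tosylhydrazone F9 (TsNHNH2; then catecholborane, NaOAc·3H2O) to 29.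

Step 3. The facial selectivity of the radical addition at C5 may be poor, because formyl and methyl on C10 differ little in size. Intermolecular olefination may also lead to oligomers in place of the seven-membered ring closure. The fallback forms the two bonds in separate steps and closes the lactone at the C4–O bond; it sets out from 7 and comes back at 9. Still–Gennari olefination of 7 (methyl bis(2,2,2-trifluoroethyl)phosphonoacetate, KHMDS, 18-crown-6) should give (Z)-enoate F10. Copper-catalysed conjugate addition of isopropenylmagnesium bromide (CuI, TMSCl), now steered anti to the large acrylate arm, should give isopropenyl ketone F11. Saponification (LiOH) should give acid F12, and acid-catalysed Markovnikov addition of the carboxyl group to the isopropenyl group (TfOH, CH2Cl2) should close the lactone to 9.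

Step 12. Condensation at the carbonyl next to quaternary C8 may be slow, and the hydrazide may displace the primary mesylate on prolonged heating. The fallback removes the C7 oxygen by radical deoxygenation; it sets out from 26 and comes back at 28. NaBH4 (MeOH, 0 °C) should reduce the C7 ketone, the caged C4′ ketone and both lactones reacting more slowly, to alcohol F13. Thiocarbonyldiimidazole should give imidazolyl thiocarbonate F14, and Barton–McCombie deoxygenation (Bu3SnH, AIBN, toluene, 90 °C) should give 28.

Further compounds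
F1 | step 11 | C12 tert-butyldimethylsilyl ether of 15 | CC1(C)OC(=O)C=C[C@@]2(C)[C@H]1CC(=O)C(CO[Si](C)(C)C(C)(C)C)[C@H]2C[Si](C)(C)OC(C)C
F2 | step 11 | C11 alcohol with C12–OTBS | CC1(C)OC(=O)C=C[C@@]2(C)[C@H]1CC(=O)C(CO[Si](C)(C)C(C)(C)C)[C@H]2CO
F3 | step 11 | C11 iodide with C12–OTBS | CC1(C)OC(=O)C=C[C@@]2(C)[C@H]1CC(=O)C(CO[Si](C)(C)C(C)(C)C)[C@H]2CI
F4 | step 11 | 4,6-dimethyl-6,7-dihydro-2-benzofuran-1,5(3H,4H)-dione | CC1C(=O)C(C)CC2=C1COC2=O
F5 | step 11 | C5′-alkylated keto butenolide (C11–C5′ bond; C12–OTBS) | CC1(C)OC(=O)C=C[C@@]2(C)[C@H]1CC(=O)C(CO[Si](C)(C)C(C)(C)C)[C@H]2C[C@@]3(C)C(=O)C(C)CC4=C3COC4=O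
F6 | step 11 | β-hydroxy ketone from F5 (C12–OH) | CC1(C)OC(=O)C=C[C@@]2(C)[C@H]1CC(=O)C(CO)[C@H]2C[C@@]3(C)C(=O)C(C)CC4=C3COC4=O
F7 | step 11 | α-methylene ketone tethered to the keto butenolide through C11 | CC1(C)OC(=O)C=C[C@@]2(C)[C@H]1CC(=O)C(=C)[C@H]2C[C@@]3(C)C(=O)C(C)CC4=C3COC4=O
F8 | step 11 | 7-oxo derivative of 29 (cage ketone) | CC1(C)OC(=O)C=C[C@@]2(C)[C@H]1CC(=O)[C@@]13C[C@@]4(C)C[C@@H]5C(=O)OC[C@]51[C@@](C)(C[C@@H]23)C4=O
F9 | step 11 | C7 p-toluenesulfonylhydrazone of F8 | CC1(C)OC(=O)C=C[C@@]2(C)[C@H]1CC(=NNS(=O)(=O)c6ccc(C)cc6)[C@@]13C[C@@]4(C)C[C@@H]5C(=O)OC[C@]51[C@@](C)(C[C@@H]23)C4=O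
F10 | step 3 | methyl (Z)-3-[(R)-1-methyl-4-oxocyclohex-2-en-1-yl]prop-2-enoate | COC(=O)/C=C\[C@@]1(C)C=CC(=O)CC1
F11 | step 3 | methyl (Z)-3-[1-methyl-4-oxo-2-(prop-1-en-2-yl)cyclohexyl]prop-2-enoate (isopropenyl trans to the acrylate arm) | COC(=O)/C=C\[C@@]1(C)[C@H](C(C)=C)CC(=O)CC1
F12 | step 3 | (Z)-3-[1-methyl-4-oxo-2-(prop-1-en-2-yl)cyclohexyl]prop-2-enoic acid | OC(=O)/C=C\[C@@]1(C)[C@H](C(C)=C)CC(=O)CC1
F13 | step 12 | C7 alcohol from 26 | CC1(C)OC(=O)C=C[C@@]2(C)[C@H]1CC(O)[C@]3(C[C@@]4(C)C[C@@H]5C(=O)OC[C@]53C(C)C4=O)[C@H]2COS(C)(=O)=O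
F14 | step 12 | C7 O-(imidazol-1-ylthiocarbonyl) derivative of F13 | CC1(C)OC(=O)C=C[C@@]2(C)[C@H]1CC(OC(=S)n6ccnc6)[C@]3(C[C@@]4(C)C[C@@H]5C(=O)OC[C@]53C(C)C4=O)[C@H]2COS(C)(=O)=O
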